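## Retrosynthetic overview

1. Target ⇒ aryl silyl ether of the target (last step: desilylation) ⇒ C9 primary alcohol **11**, with the angelate put on late and both (R)-2-methylbutanoates already in place.
2. The C9 CH2OH of **11** ⇒ terminal glycol of adduct **8** (glycol cleavage, then reduction); the stereocenter bought with L-erythrulose is erased once it has set C8.
3. Key disconnection: aryl–C8 bond, made by a nickel-catalysed electroreductive arylation of chiral ketone **4** with aryl bromide **7**; C8 is set by 1,2-induction from the erythrulose stereocenter.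
4. Pieces: L-erythrulose, (R)-2-methylbutanoic acid (used twice), 2-bromo-5-(hydroxymethyl)phenol, angelic acid.
5. Rings: the benzene ring is bought; the only ring made is the temporary dioxolane (step 1), opened again in step 5.

Assumption: L-erythrulose, (R)-2-methylbutanoic acid, 2-bromo-5-(hydroxymethyl)phenol and angelic acid are taken as purchasable.

Abbreviations: TBS = tert-butyldimethylsilyl; TES = triethylsilyl; bpy = 2,2'-bipyridine; DMA = N,N-dimethylacetamide; Ar' = 2-(TBS-oxy)-4-({[(2R)-2-methylbutanoyl]oxy}methyl)phenyl. Locants: C8 = carbinol carbon, C9 = angelate arm, C10 = methylbutanoate arm, C7 = benzylic CH2.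

## Route

Step 1
Reactants: 1 L-erythrulose
Product: 2 3,4-O-isopropylidene-L-erythrulose
Conditions: 2,2-dimethoxypropane, acetone, camphorsulfonic acid (cat.), rt
Reagents that add atoms: 2,2-dimethoxypropane, COC(C)(C)OC
Why: Acid-catalysed transacetalization closes the favoured five-membered acetonide on the vicinal 3,4-diol and leaves the primary α-ketol OH free; the bought (S) center is untouched.

Step 2
Reactants: 2 3,4-O-isopropylidene-L-erythrulose; 3 (2R)-2-methylbutanoic acid
Product: 4 2-[(4S)-2,2-dimethyl-1,3-dioxolan-4-yl]-2-oxoethyl (2R)-2-methylbutanoate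
Conditions: N,N'-diisopropylcarbodiimide, DMAP (5 mol %), CH2Cl2, 0 °C
Reagents that add atoms: none
Why: Steglich esterification of the only free (primary) hydroxyl at 0 °C, mild enough to leave the α-alkoxy ketone center and the α-branched acid unepimerized.

Step 3
Reactants: 5 2-bromo-5-(hydroxymethyl)phenol; 3 (2R)-2-methylbutanoic acid
Product: 7 {4-bromo-3-[(tert-butyldimethylsilyl)oxy]phenyl}methyl (2R)-2-methylbutanoate, via phenol ester 6 (not isolated)
Conditions: PPh3, DIAD, THF, 0 °C to rt; then imidazole, TBSCl, rt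
Reagents that add atoms: tert-butyldimethylsilyl chloride, CC(C)(C)[Si](C)(C)Cl
Why: Mitsunobu esterification activates only the benzylic alcohol and the carboxylic acid (far more acidic than the phenol) is the pronucleophile, so the phenol stays free and is then silylated in the same flask.

Step 4
Reactants: 4 2-[(4S)-2,2-dimethyl-1,3-dioxolan-4-yl]-2-oxoethyl (2R)-2-methylbutanoate; 7 {4-bromo-3-[(tert-butyldimethylsilyl)oxy]phenyl}methyl (2R)-2-methylbutanoate
Product: 8 (2R)-2-Ar'-2-[(4S)-2,2-dimethyl-1,3-dioxolan-4-yl]-2-hydroxyethyl (2R)-2-methylbutanoate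
Conditions: undivided cell, sacrificial Mg anode, nickel-foam cathode, NiBr2(bpy) (10 mol %), MgBr2 (0.3 equiv), Bu4NBr (0.1 M), THF/DMA 4:1, 0 °C, 5 mA cm-2, 2.2 F mol-1; aq. NH4Cl at 0 °C
Reagents that add atoms: none
Why: Proposed new method: nickel-catalysed electroreductive Barbier-type 1,2-arylation of a chelating, non-activated α,α'-dioxygenated dialkyl ketone (closest known reaction type: nickel-mediated reductive and electroreductive additions of aryl halides to aldehydes and activated ketones, and the stoichiometric chelation-controlled Grignard addition to O-protected erythrulose acetonides); zerovalent nickel formed at the cathode inserts into the C–Br bond of 7, one-electron reduction of the resulting aryl complex of divalent nickel gives a nucleophilic aryl complex of monovalent nickel that adds to the carbonyl of 4 while magnesium ions released from the anode hold the ketone oxygen and the dioxolane oxygen on the stereocenter in a five-membered chelate, so the aryl group enters anti to the dioxolane CH2 (Cram cyclic model) and sets C8 as R, and because neither a free aryl Grignard reagent nor a ketyl is formed the three ester groups and the α-acyloxy ketone survive.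

Step 5
Reactants: 8 (2R)-2-Ar'-2-[(4S)-2,2-dimethyl-1,3-dioxolan-4-yl]-2-hydroxyethyl (2R)-2-methylbutanoate
Product: 11 (2S)-2-Ar'-2,3-dihydroxypropyl (2R)-2-methylbutanoate, via triol 9 (not isolated), via aldehyde 10 (not isolated)
Conditions: H5IO6 (1.2 equiv), EtOAc, 0 °C to rt; filter, concentrate; then NaBH4, EtOH, -20 °C, AcOH quench
Reagents that add atoms: none
Why: Periodic acid hydrolyses the terminal acetonide and cleaves the unhindered primary–secondary glycol (Malaprade cleavage) much faster than the congested tertiary–secondary one, and cold borohydride reduction gives the C9 alcohol; C8 is not touched (its descriptor changes to S only through CIP priorities).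

Step 6
Reactants: 11 (2S)-2-Ar'-2,3-dihydroxypropyl (2R)-2-methylbutanoate; 12 angelic acid
Product: 14 (2R)-2-Ar'-2-hydroxy-3-{[(2R)-2-methylbutanoyl]oxy}propyl (2Z)-2-methylbut-2-enoate, via mixed anhydride 13 (not isolated)
Conditions: 12, 2,4,6-trichlorobenzoyl chloride, Et3N, toluene, rt, 2 h; then 11, 60 °C
Reagents that add atoms: none
Why: Yamaguchi mixed-anhydride esterification run without DMAP acylates the primary alcohol (the tertiary alcohol is inert, the phenol is silylated) and avoids the nucleophile-induced Z to E isomerization of the angeloyl group.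

Step 7
Reactants: 14 (2R)-2-Ar'-2-hydroxy-3-{[(2R)-2-methylbutanoyl]oxy}propyl (2Z)-2-methylbut-2-enoate
Product: 15 (2R)-2-hydroxy-2-[2-hydroxy-4-({[(2R)-2-methylbutanoyl]oxy}methyl)phenyl]-3-{[(2R)-2-methylbutanoyl]oxy}propyl (2Z)-2-methylbut-2-enoate
Conditions: Bu4NF, AcOH (1:1), THF, 0 °C
Reagents that add atoms: none
Why: Fluoride-mediated cleavage of the aryl silyl ether, buffered with acetic acid so that no alkoxide or phenoxide is present to trigger acyl migration between O9, O10 and O8.

## Compound list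

1 | L-erythrulose, (3S)-1,3,4-trihydroxybutan-2-one | OCC(=O)[C@@H](O)CO | starting material
2 | 3,4-O-isopropylidene-L-erythrulose, 1-[(4S)-2,2-dimethyl-1,3-dioxolan-4-yl]-2-hydroxyethan-1-one | OCC(=O)[C@@H]1COC(C)(C)O1 | intermediate
3 | (2R)-2-methylbutanoic acid | CC[C@@H](C)C(=O)O | starting material
4 | 2-[(4S)-2,2-dimethyl-1,3-dioxolan-4-yl]-2-oxoethyl (2R)-2-methylbutanoate | CC[C@@H](C)C(=O)OCC(=O)[C@@H]1COC(C)(C)O1 | intermediate
5 | 2-bromo-5-(hydroxymethyl)phenol | OCc1ccc(Br)c(O)c1 | starting material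
6 | (4-bromo-3-hydroxyphenyl)methyl (2R)-2-methylbutanoate | CC[C@@H](C)C(=O)OCc1ccc(Br)c(O)c1 | intermediate
7 | {4-bromo-3-[(tert-butyldimethylsilyl)oxy]phenyl}methyl (2R)-2-methylbutanoate | CC[C@@H](C)C(=O)OCc1ccc(Br)c(O[Si](C)(C)C(C)(C)C)c1 | intermediate
8 | (2R)-2-Ar'-2-[(4S)-2,2-dimethyl-1,3-dioxolan-4-yl]-2-hydroxyethyl (2R)-2-methylbutanoate | CC[C@@H](C)C(=O)OC[C@](O)(c1ccc(COC(=O)[C@H](C)CC)cc1O[Si](C)(C)C(C)(C)C)[C@@H]1COC(C)(C)O1 | intermediate
9 | (2R,3S)-2-Ar'-2,3,4-trihydroxybutyl (2R)-2-methylbutanoate | CC[C@@H](C)C(=O)OC[C@](O)(c1ccc(COC(=O)[C@H](C)CC)cc1O[Si](C)(C)C(C)(C)C)[C@@H](O)CO | intermediate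
10 | (2R)-2-Ar'-2-hydroxy-3-oxopropyl (2R)-2-methylbutanoate | CC[C@@H](C)C(=O)OC[C@](O)(c1ccc(COC(=O)[C@H](C)CC)cc1O[Si](C)(C)C(C)(C)C)C=O | intermediate
11 | (2S)-2-Ar'-2,3-dihydroxypropyl (2R)-2-methylbutanoate | CC[C@@H](C)C(=O)OC[C@](O)(c1ccc(COC(=O)[C@H](C)CC)cc1O[Si](C)(C)C(C)(C)C)CO | intermediate
12 | angelic acid, (2Z)-2-methylbut-2-enoic acid | C/C=C(/C)C(=O)O | starting material
13 | (2Z)-2-methylbut-2-enoic 2,4,6-trichlorobenzoic anhydride | C/C=C(/C)C(=O)OC(=O)c1c(Cl)cc(Cl)cc1Cl | intermediate
14 | (2R)-2-Ar'-2-hydroxy-3-{[(2R)-2-methylbutanoyl]oxy}propyl (2Z)-2-methylbut-2-enoate | C/C=C(/C)C(=O)OC[C@](O)(COC(=O)[C@H](C)CC)c1ccc(COC(=O)[C@H](C)CC)cc1O[Si](C)(C)C(C)(C)C | intermediate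
15 | (2R)-2-hydroxy-2-[2-hydroxy-4-({[(2R)-2-methylbutanoyl]oxy}methyl)phenyl]-3-{[(2R)-2-methylbutanoyl]oxy}propyl (2Z)-2-methylbut-2-enoate | C/C=C(/C)C(=O)OC[C@](O)(COC(=O)[C@H](C)CC)c1ccc(COC(=O)[C@H](C)CC)cc1O | target

## Count and risks

Total steps: 7. Longest linear sequence: 6 (steps 1, 2, 4, 5, 6, 7).

**Most likely to fail, 1: step 4 (the proposed new electroreductive arylation).** The aryl–nickel addition to a hindered ketone may lose to biaryl or hydrodehalogenation, and the amide cosolvent may weaken the magnesium chelate and lower the diastereoselectivity. The fallback uses known chemistry and sets out from 7 and 4. A copper-catalysed aromatic Finkelstein exchange (CuI 10 mol %, NaI, racemic trans-N,N'-dimethylcyclohexane-1,2-diamine, dioxane, 110 °C) converts 7 into {3-[(tert-butyldimethylsilyl)oxy]-4-iodophenyl}methyl (2R)-2-methylbutanoate F1. Iodine–magnesium exchange with iPrMgCl·LiCl (THF, -40 °C, ester tolerated) gives the arylmagnesium chloride F2, used in solution. MgBr2·OEt2 and ketone 4 are then added at -78 °C; this chelation-controlled Grignard addition is established for O-protected erythrulose acetonides and gives the same diastereomer. The fallback comes back to the route at 8.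

**Most likely to fail, 2: step 5 (acetonide cleavage, glycol cleavage, reduction).** The 1,2,3-triol 9 can be over-cleaved at the internal glycol or at the α-hydroxy aldehyde stage, and aldehyde 10 can undergo α-ketol rearrangement. The fallback sets out from 8. The tertiary alcohol is silylated (TESOTf, 2,6-lutidine, CH2Cl2, -78 to 0 °C) to the C8 triethylsilyl ether F3, which blocks the internal glycol. H5IO6 in EtOAc then gives the O8-silylated aldehyde F4, and NaBH4 (EtOH, -20 °C) gives the O8-silylated primary alcohol F5. Pyridinium p-toluenesulfonate in MeOH removes the TES group while the aryl TBS ether stays. The fallback comes back at 11.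

**Most likely to fail, 3: step 6 (angeloylation).** Risks are partial Z to E isomerization to the tiglate and base- or heat-induced migration of the methylbutanoyl group from O10 to O9, which would epimerize C8. The fallback sets out from 11 and builds the Z alkene after the acylation. Coupling with 2-[bis(2,2,2-trifluoroethoxy)phosphoryl]propanoic acid (N,N'-diisopropylcarbodiimide, DMAP cat., CH2Cl2, 0 °C) gives the phosphonopropanoate ester F6. Still–Gennari olefination with acetaldehyde (KN(SiMe3)2, 18-crown-6, THF, -78 °C) then gives the Z-configured angelate. The fallback comes back at 14.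

## Further compounds

F1 | step 4 | {3-[(tert-butyldimethylsilyl)oxy]-4-iodophenyl}methyl (2R)-2-methylbutanoate | CC[C@@H](C)C(=O)OCc1ccc(I)c(O[Si](C)(C)C(C)(C)C)c1
F2 | step 4 | chlorido{2-[(tert-butyldimethylsilyl)oxy]-4-({[(2R)-2-methylbutanoyl]oxy}methyl)phenyl}magnesium (LiCl complex) | CC[C@@H](C)C(=O)OCc1ccc([Mg]Cl)c(O[Si](C)(C)C(C)(C)C)c1
F3 | step 5 | (2R)-2-Ar'-2-[(4S)-2,2-dimethyl-1,3-dioxolan-4-yl]-2-[(triethylsilyl)oxy]ethyl (2R)-2-methylbutanoate | CC[C@@H](C)C(=O)OC[C@](O[Si](CC)(CC)CC)(c1ccc(COC(=O)[C@H](C)CC)cc1O[Si](C)(C)C(C)(C)C)[C@@H]1COC(C)(C)O1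
F4 | step 5 | (2R)-2-Ar'-3-oxo-2-[(triethylsilyl)oxy]propyl (2R)-2-methylbutanoate | CC[C@@H](C)C(=O)OC[C@](O[Si](CC)(CC)CC)(c1ccc(COC(=O)[C@H](C)CC)cc1O[Si](C)(C)C(C)(C)C)C=O
F5 | step 5 | (2S)-2-Ar'-3-hydroxy-2-[(triethylsilyl)oxy]propyl (2R)-2-methylbutanoate | CC[C@@H](C)C(=O)OC[C@](O[Si](CC)(CC)CC)(c1ccc(COC(=O)[C@H](C)CC)cc1O[Si](C)(C)C(C)(C)C)CO
F6 | step 6 | (2R)-2-Ar'-2-hydroxy-3-{[(2R)-2-methylbutanoyl]oxy}propyl 2-[bis(2,2,2-trifluoroethoxy)phosphoryl]propanoate (both epimers at the phosphonate carbon) | CC[C@@H](C)C(=O)OC[C@](O)(c1ccc(COC(=O)[C@H](C)CC)cc1O[Si](C)(C)C(C)(C)C)COC(=O)C(C)P(=O)(OCC(F)(F)F)OCC(F)(F)F
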